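**Plan**

- Cuts: first O1–C8a of ring C (aryl ether → ortho-fluoroaryl ketone carrying a silylated 2S carbinol), then C4–C4a (aryllithium + Weinreb amide), the C8–CH2 bond of the diol chain (arylmagnesium + methyl (S)-glycidate, then MeMgBr) and the C6–prenyl bond (aryl iodide).
- Enabling feature: ring A alternates heteroatoms (C5, C7, C8a) with three different carbon groups (C4a, C6, C8). C8a is the β-carbon of the C4 ketone, so with F at C8a the unit C4(=O)–C4a=C8a–F is a vinylogous acyl fluoride six atoms from the C2 oxygen.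
- In 5-fluororesorcinol the C–F carbon becomes C8a, the carbon between the oxygens becomes C6, and the two equivalent CH groups ortho to fluorine become C8 and C4a. The 6-prenyl/8-diol pattern is therefore fixed by symmetry; fluorine directs both lithiations and then leaves.
- Forward: ring A is substituted stepwise (C6, C8, C4a), ring B arrives with the acyl chain, ring C is closed last by fluoride-triggered O1–C8a bond formation, and one acid step removes the MOM and acetonide groups.
- Stereochemistry: side-chain C2 comes from methyl (S)-glycidate (stereocentre untouched). Chromanone C2 comes from asymmetric transfer hydrogenation of a β-keto Weinreb amide and is retained because the ring closure does not break the C2–O bond.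

Key step: step 11

Remark: the SMILES is read as 2S at the chromanone and 2S in the 2,3-dihydroxy-3-methylbutyl chain; flavanone numbering (O1, C2–C4, C4a, C5–C8, C8a) is used throughout.

**Route**

Step 1
Reactants: 1 5-fluorobenzene-1,3-diol
Product: 2 5-fluoro-2-iodobenzene-1,3-diol
Conditions: I2 (1.05 equiv), NaHCO3, H2O, 0 °C to rt
Reagents that add atoms: iodine, [I][I]
Why: Electrophilic aromatic iodination of the resorcinol monoanion in aqueous bicarbonate goes between the two oxygens (the standard way to 2-iodoresorcinols) and the other two positions are further deactivated by the ortho fluorine, so the iodine should mark the future C6.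

Step 2
Reactants: 2 5-fluoro-2-iodobenzene-1,3-diol
Product: 3 5-fluoro-2-iodo-1,3-bis(methoxymethoxy)benzene
Conditions: MOMCl, i-Pr2NEt, CH2Cl2, 0 °C to rt
Reagents that add atoms: chloromethyl methyl ether, COCCl
Why: Standard O-alkylation of phenols gives the MOM ethers, which resist organometallics and fluoride and later act as ortho-directing groups.

Step 3
Reactants: 3 5-fluoro-2-iodo-1,3-bis(methoxymethoxy)benzene
Product: 5 5-fluoro-1,3-bis(methoxymethoxy)-2-(3-methylbut-2-en-1-yl)benzene, via arylmagnesium chloride 4 (not isolated)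
Conditions: i-PrMgCl·LiCl, THF, −20 to 0 °C; then CuBr·SMe2 (5 mol%), prenyl bromide, 0 °C to rt
Reagents that add atoms: 1-bromo-3-methylbut-2-ene, CC(C)=CCBr
Why: Iodine–magnesium exchange followed by copper-catalysed allylic substitution should give the linear prenyl arene, because attack at the CH2 terminus avoids a quaternary benzylic carbon between two ortho substituents.

Step 4
Reactants: 5 5-fluoro-1,3-bis(methoxymethoxy)-2-(3-methylbut-2-en-1-yl)benzene; 6 methyl (2S)-oxirane-2-carboxylate
Product: 10 (2S)-1-[6-fluoro-2,4-bis(methoxymethoxy)-3-(3-methylbut-2-en-1-yl)phenyl]-3-methylbutane-2,3-diol, via aryllithium 7 (not isolated), via arylmagnesium bromide 8 (not isolated), via hydroxy ester 9 (not isolated)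
Conditions: s-BuLi, THF, −78 °C; MgBr2·OEt2, −78 to −40 °C; CuBr·SMe2 (10 mol%), then 6, −40 to −20 °C; MeMgBr (4 equiv), −20 to 0 °C; aq NH4Cl
Reagents that add atoms: methylmagnesium bromide, C[Mg]Br
Why: Directed ortho-lithiation takes one of the two equivalent CH positions between F and OMOM, transmetalation to magnesium stops loss of LiF, copper-catalysed SN2 opening of the glycidate at its CH2 terminus leaves the stereocentre untouched (S, from the chiral pool), and double Grignard addition to the ester then builds the tertiary carbinol in the same flask.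

Step 5
Reactants: 10 (2S)-1-[6-fluoro-2,4-bis(methoxymethoxy)-3-(3-methylbut-2-en-1-yl)phenyl]-3-methylbutane-2,3-diol
Product: 11 (4S)-4-{[6-fluoro-2,4-bis(methoxymethoxy)-3-(3-methylbut-2-en-1-yl)phenyl]methyl}-2,2,5,5-tetramethyl-1,3-dioxolane
Conditions: Me2C(OMe)2, PPTS (cat.), CH2Cl2, rt
Reagents that add atoms: 2,2-dimethoxypropane, COC(C)(C)OC
Why: Acid-catalysed transketalisation gives the acetonide, which masks both side-chain hydroxyls so that neither can later compete for the aryl fluoride.

Step 6
Reactants: 12 methyl 4-hydroxybenzoate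
Product: 13 methyl 4-(methoxymethoxy)benzoate
Conditions: MOMCl, i-Pr2NEt, CH2Cl2, 0 °C to rt
Reagents that add atoms: chloromethyl methyl ether, COCCl
Why: Standard MOM protection of a phenol, chosen because this ether survives base, aryllithium and fluoride and falls in the final acid step.

Step 7
Reactants: 13 methyl 4-(methoxymethoxy)benzoate; 14 N-methoxy-N-methylacetamide
Product: 16 N-methoxy-3-[4-(methoxymethoxy)phenyl]-N-methyl-3-oxopropanamide, via amide enolate 15 (not isolated)
Conditions: 14, LiN(i-Pr)2 (2.2 equiv), THF, −78 °C; then 13, −78 to 0 °C; aq NH4Cl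
Reagents that add atoms: none
Why: Crossed Claisen condensation, in which the lithium enolate of the Weinreb acetamide acylates the non-enolisable aryl ester and the β-keto amide is held as its enolate by the second equivalent of base until work-up.

Step 8
Reactants: 16 N-methoxy-3-[4-(methoxymethoxy)phenyl]-N-methyl-3-oxopropanamide
Product: 17 (3S)-3-hydroxy-N-methoxy-3-[4-(methoxymethoxy)phenyl]-N-methylpropanamide
Conditions: RuCl[(S,S)-TsDPEN](p-cymene) (1 mol%), HCO2H/Et3N (5:2), CH2Cl2, 25 °C
Reagents that add atoms: none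
Why: Noyori asymmetric transfer hydrogenation of the aryl ketone with the (S,S)-TsDPEN catalyst should give the S carbinol, the sense established for aryl alkyl ketones, through the CH–π-organised six-membered hydride transfer.

Step 9
Reactants: 17 (3S)-3-hydroxy-N-methoxy-3-[4-(methoxymethoxy)phenyl]-N-methylpropanamide
Product: 18 (3S)-N-methoxy-3-[4-(methoxymethoxy)phenyl]-N-methyl-3-[(triethylsilyl)oxy]propanamide
Conditions: Et3SiCl, imidazole, DMF, 0 °C to rt
Reagents that add atoms: chlorotriethylsilane, CC[Si](Cl)(CC)CC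
Why: Routine silylation of a secondary alcohol gives a TES ether that survives the aryllithium and serves as the fluoride-labile trigger of the ring closure.

Step 10
Reactants: 11 (4S)-4-{[6-fluoro-2,4-bis(methoxymethoxy)-3-(3-methylbut-2-en-1-yl)phenyl]methyl}-2,2,5,5-tetramethyl-1,3-dioxolane; 18 (3S)-N-methoxy-3-[4-(methoxymethoxy)phenyl]-N-methyl-3-[(triethylsilyl)oxy]propanamide
Product: 20 (3S)-1-{2-fluoro-4,6-bis(methoxymethoxy)-5-(3-methylbut-2-en-1-yl)-3-{[(4S)-2,2,5,5-tetramethyl-1,3-dioxolan-4-yl]methyl}phenyl}-3-[4-(methoxymethoxy)phenyl]-3-[(triethylsilyl)oxy]propan-1-one, via aryllithium 19 (not isolated)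
Conditions: 11, s-BuLi, THF, −78 °C; then 18, −78 to −60 °C; aq NH4Cl at −60 °C
Reagents that add atoms: none
Why: Directed ortho-lithiation at the only remaining ring CH (acidified by the adjacent F and OMOM) followed by Weinreb ketone synthesis should give the ketone, the chelated tetrahedral intermediate preventing over-addition and the low temperature preventing loss of LiF.

Step 11
Reactants: 20 (3S)-1-{2-fluoro-4,6-bis(methoxymethoxy)-5-(3-methylbut-2-en-1-yl)-3-{[(4S)-2,2,5,5-tetramethyl-1,3-dioxolan-4-yl]methyl}phenyl}-3-[4-(methoxymethoxy)phenyl]-3-[(triethylsilyl)oxy]propan-1-one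
Product: 22 (2S)-5,7-bis(methoxymethoxy)-2-[4-(methoxymethoxy)phenyl]-6-(3-methylbut-2-en-1-yl)-8-{[(4S)-2,2,5,5-tetramethyl-1,3-dioxolan-4-yl]methyl}-2,3-dihydro-4H-chromen-4-one, via cesium alkoxide 21 (not isolated)
Conditions: CsF (0.3 equiv), anhydrous DMF, 0 °C to rt; pH 7 buffer
Reagents that add atoms: none
Why: Fluoride attacks silicon and frees the C2 alkoxide, which adds to C8a, the β-carbon of the vinylogous acyl fluoride C4(=O)–C4a=C8a–F, to give a Meisenheimer enolate delocalised onto the C4 carbonyl; loss of fluoride restores ring A and returns the catalyst (addition–elimination SNAr, net transfer of fluorine from carbon to silicon). The closest known reaction types are the fluoride- or base-catalysed SNAr etherification of silyl ethers with activated aryl fluorides and the intramolecular alkoxide SNAr onto ortho-fluoroaryl ketones that closes benzo-fused six-membered oxygen heterocycles. Ring C closes in a formally 6-endo-trig mode with respect to the C4a=C8a bond through which the charge flows to C4=O, the forming ring holding the ketone coplanar with ring A. No new stereocentre is created: the C2–O bond is not broken, so the S configuration from step 8 should be retained. The step needs chemoselectivity for cyclisation over retro-aldol cleavage or β-elimination of silanolate, and freedom from epimerisation of the base-sensitive product; both are addressed by the absence of stoichiometric base, the only base being the transient alkoxide. Regioselectivity for C8a over C5 and over the side-chain oxygens is secured by the single fluorine, which sits only at C8a, and by the acetonide.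

Step 12
Reactants: 22 (2S)-5,7-bis(methoxymethoxy)-2-[4-(methoxymethoxy)phenyl]-6-(3-methylbut-2-en-1-yl)-8-{[(4S)-2,2,5,5-tetramethyl-1,3-dioxolan-4-yl]methyl}-2,3-dihydro-4H-chromen-4-one
Product: 23 (2S)-8-[(2S)-2,3-dihydroxy-3-methylbutyl]-5,7-dihydroxy-2-(4-hydroxyphenyl)-6-(3-methylbut-2-en-1-yl)-2,3-dihydro-4H-chromen-4-one
Conditions: 1 M HCl, MeOH–H2O, 40 °C
Reagents that add atoms: none
Why: Acid-catalysed transacetalisation removes the three MOM ethers and the acetonide in one operation under conditions mild enough for the prenyl group and without the base that would open the chromanone, so both stereocentres should stay S.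

**Compound list**

1 | 5-fluorobenzene-1,3-diol | Oc1cc(O)cc(F)c1 | starting material
2 | 5-fluoro-2-iodobenzene-1,3-diol | Oc1cc(F)cc(O)c1I | intermediate
3 | 5-fluoro-2-iodo-1,3-bis(methoxymethoxy)benzene | COCOc1cc(F)cc(OCOC)c1I | intermediate
4 | [4-fluoro-2,6-bis(methoxymethoxy)phenyl]magnesium chloride | COCOc1cc(F)cc(OCOC)c1[Mg]Cl | intermediate
5 | 5-fluoro-1,3-bis(methoxymethoxy)-2-(3-methylbut-2-en-1-yl)benzene | COCOc1cc(F)cc(OCOC)c1CC=C(C)C | intermediate
6 | methyl (2S)-oxirane-2-carboxylate | COC(=O)[C@@H]1CO1 | starting material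
7 | [6-fluoro-2,4-bis(methoxymethoxy)-3-(3-methylbut-2-en-1-yl)phenyl]lithium | [Li]c1c(F)cc(OCOC)c(CC=C(C)C)c1OCOC | intermediate
8 | [6-fluoro-2,4-bis(methoxymethoxy)-3-(3-methylbut-2-en-1-yl)phenyl]magnesium bromide | Br[Mg]c1c(F)cc(OCOC)c(CC=C(C)C)c1OCOC | intermediate
9 | methyl (2S)-3-[6-fluoro-2,4-bis(methoxymethoxy)-3-(3-methylbut-2-en-1-yl)phenyl]-2-hydroxypropanoate (present in the flask as its bromomagnesium alkoxide) | COCOc1cc(F)c(C[C@H](O)C(=O)OC)c(OCOC)c1CC=C(C)C | intermediate
10 | (2S)-1-[6-fluoro-2,4-bis(methoxymethoxy)-3-(3-methylbut-2-en-1-yl)phenyl]-3-methylbutane-2,3-diol | COCOc1cc(F)c(C[C@H](O)C(C)(C)O)c(OCOC)c1CC=C(C)C | intermediate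
11 | (4S)-4-{[6-fluoro-2,4-bis(methoxymethoxy)-3-(3-methylbut-2-en-1-yl)phenyl]methyl}-2,2,5,5-tetramethyl-1,3-dioxolane | COCOc1cc(F)c(C[C@H](OC(C)(C)O2)C2(C)C)c(OCOC)c1CC=C(C)C | intermediate
12 | methyl 4-hydroxybenzoate | COC(=O)c1ccc(O)cc1 | starting material
13 | methyl 4-(methoxymethoxy)benzoate | COCOc1ccc(cc1)C(=O)OC | intermediate
14 | N-methoxy-N-methylacetamide | CC(=O)N(C)OC | starting material
15 | lithium 1-[methoxy(methyl)amino]ethenolate | [Li]OC(=C)N(C)OC | intermediate
16 | N-methoxy-3-[4-(methoxymethoxy)phenyl]-N-methyl-3-oxopropanamide | COCOc1ccc(cc1)C(=O)CC(=O)N(C)OC | intermediate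
17 | (3S)-3-hydroxy-N-methoxy-3-[4-(methoxymethoxy)phenyl]-N-methylpropanamide | CON(C)C(=O)C[C@@H](c1ccc(OCOC)cc1)O | intermediate
18 | (3S)-N-methoxy-3-[4-(methoxymethoxy)phenyl]-N-methyl-3-[(triethylsilyl)oxy]propanamide | CON(C)C(=O)C[C@@H](c1ccc(OCOC)cc1)O[Si](CC)(CC)CC | intermediate
19 | {2-fluoro-4,6-bis(methoxymethoxy)-5-(3-methylbut-2-en-1-yl)-3-{[(4S)-2,2,5,5-tetramethyl-1,3-dioxolan-4-yl]methyl}phenyl}lithium | COCOc1c([Li])c(F)c(C[C@H](OC(C)(C)O2)C2(C)C)c(OCOC)c1CC=C(C)C | intermediate
20 | (3S)-1-{2-fluoro-4,6-bis(methoxymethoxy)-5-(3-methylbut-2-en-1-yl)-3-{[(4S)-2,2,5,5-tetramethyl-1,3-dioxolan-4-yl]methyl}phenyl}-3-[4-(methoxymethoxy)phenyl]-3-[(triethylsilyl)oxy]propan-1-one | COCOc1c(C(=O)C[C@@H](c2ccc(OCOC)cc2)O[Si](CC)(CC)CC)c(F)c(C[C@H](OC(C)(C)O3)C3(C)C)c(OCOC)c1CC=C(C)C | intermediate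
21 | cesium (1S)-3-{2-fluoro-4,6-bis(methoxymethoxy)-5-(3-methylbut-2-en-1-yl)-3-{[(4S)-2,2,5,5-tetramethyl-1,3-dioxolan-4-yl]methyl}phenyl}-1-[4-(methoxymethoxy)phenyl]-3-oxopropan-1-olate | COCOc1c(C(=O)C[C@@H](c2ccc(OCOC)cc2)[O-])c(F)c(C[C@H](OC(C)(C)O3)C3(C)C)c(OCOC)c1CC=C(C)C.[Cs+] | intermediate
22 | (2S)-5,7-bis(methoxymethoxy)-2-[4-(methoxymethoxy)phenyl]-6-(3-methylbut-2-en-1-yl)-8-{[(4S)-2,2,5,5-tetramethyl-1,3-dioxolan-4-yl]methyl}-2,3-dihydro-4H-chromen-4-one | CC(C)=CCc1c(OCOC)c(C[C@H](OC(C)(C)O3)C3(C)C)c2c(c1OCOC)C(=O)C[C@@H](c1ccc(OCOC)cc1)O2 | intermediate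
23 | (2S)-8-[(2S)-2,3-dihydroxy-3-methylbutyl]-5,7-dihydroxy-2-(4-hydroxyphenyl)-6-(3-methylbut-2-en-1-yl)-2,3-dihydro-4H-chromen-4-one | CC(C)=CCc1c(O)c(C[C@H](O)C(C)(C)O)c2c(c1O)C(=O)C[C@@H](c1ccc(O)cc1)O2 | target

**Step count and risks**

Total step count: 12. Longest linear sequence: 8 steps (steps 1–5 and 10–12, from 5-fluorobenzene-1,3-diol).

First risk, step 11. The freed alkoxide may fragment by retro-aldol cleavage, or fluoride may trigger β-elimination of silanolate, faster than the ring closes; the product may also lose configuration at C2 by ring opening to the chalcone. The fallback keeps the O1–C8a SNAr but runs it on an enolate oxygen that cannot fragment, and brings in ring B afterwards. It sets out from 11: lithiation as in step 10 and trapping with 14 should give the aryl methyl ketone F1. Claisen formylation with ethyl formate and NaH (THF, then warming in DMF) should let the enolate oxygen of the β-keto aldehyde displace the fluoride and give the 2-unsubstituted chromone F2. Palladium-catalysed asymmetric conjugate addition of [4-(methoxymethoxy)phenyl]boronic acid (Pd(OCOCF3)2, the tert-butyl pyridine–oxazoline ligand enantiomer that delivers the 2S product, NH4PF6, H2O, 1,2-dichloroethane, 60 °C) should then return to the route at 22.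

Second risk, step 10. The doubly ortho-substituted aryllithium may add too slowly to the amide at the temperatures at which it is stable, so that loss of LiF (aryne formation) or deprotonation of the amide with β-elimination of silanolate takes over. The fallback uses a faster electrophile and adjusts the oxidation level afterwards. It sets out from 18: reduction with i-Bu2AlH (THF, −78 °C) should give the silyloxy aldehyde F3. Addition of aryllithium 19 at −78 °C should give the benzylic carbinol F4 as a mixture of epimers at the new carbinol carbon, which does not matter. Oxidation with Dess–Martin periodinane (NaHCO3 buffer, CH2Cl2) should return to the route at 20.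

Third risk, step 4. The copper-catalysed opening may lose to 1,2-addition of the arylmagnesium to the glycidate ester, or the hindered arylmetal may open the epoxide too slowly and be quenched. The fallback finishes the tertiary carbinol on the small fragment first and opens a simple epoxide under Lewis acid activation. It sets out from 6: MeMgBr (2 equiv, THF, −78 °C) should give the epoxy alcohol F5, and Et3SiOSO2CF3 with 2,6-lutidine its silyl ether F6. Opening of F6 by aryllithium 7 with BF3·OEt2 (THF, −78 °C) should give the mono-silylated diol F7, and Bu4NF in THF should return to the route at 10.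

Further compounds
F1 | step 11 | 1-{2-fluoro-4,6-bis(methoxymethoxy)-5-(3-methylbut-2-en-1-yl)-3-{[(4S)-2,2,5,5-tetramethyl-1,3-dioxolan-4-yl]methyl}phenyl}ethan-1-one | CC(=O)c1c(F)c(C[C@H](OC(C)(C)O2)C2(C)C)c(OCOC)c(CC=C(C)C)c1OCOC
F2 | step 11 | 5,7-bis(methoxymethoxy)-6-(3-methylbut-2-en-1-yl)-8-{[(4S)-2,2,5,5-tetramethyl-1,3-dioxolan-4-yl]methyl}-4H-chromen-4-one | O=c1ccoc2c1c(OCOC)c(CC=C(C)C)c(OCOC)c2C[C@H](OC(C)(C)O3)C3(C)C
F3 | step 10 | (3S)-3-[4-(methoxymethoxy)phenyl]-3-[(triethylsilyl)oxy]propanal | O=CC[C@@H](c1ccc(OCOC)cc1)O[Si](CC)(CC)CC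
F4 | step 10 | (3S)-1-{2-fluoro-4,6-bis(methoxymethoxy)-5-(3-methylbut-2-en-1-yl)-3-{[(4S)-2,2,5,5-tetramethyl-1,3-dioxolan-4-yl]methyl}phenyl}-3-[4-(methoxymethoxy)phenyl]-3-[(triethylsilyl)oxy]propan-1-ol (both C1 epimers) | COCOc1c(C(O)C[C@@H](c2ccc(OCOC)cc2)O[Si](CC)(CC)CC)c(F)c(C[C@H](OC(C)(C)O3)C3(C)C)c(OCOC)c1CC=C(C)C
F5 | step 4 | 2-[(2S)-oxiran-2-yl]propan-2-ol | C1[C@H](O1)C(C)(C)O
F6 | step 4 | triethyl({2-[(2S)-oxiran-2-yl]propan-2-yl}oxy)silane | C1[C@H](O1)C(C)(C)O[Si](CC)(CC)CC
F7 | step 4 | (2S)-1-[6-fluoro-2,4-bis(methoxymethoxy)-3-(3-methylbut-2-en-1-yl)phenyl]-3-methyl-3-[(triethylsilyl)oxy]butan-2-ol | COCOc1cc(F)c(C[C@H](O)C(C)(C)O[Si](CC)(CC)CC)c(OCOC)c1CC=C(C)C
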